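The target is the all-syn (2S,3S,5S)-1,7-diarylheptane-2,3,5-triol. It is opened at the C2–C3 bond of the vicinal diol. This gives a two-carbon piece (C1–C2) carrying the 4-hydroxyphenyl ring (ring B) and a five-carbon piece (C3–C7) carrying the 4-hydroxy-3-methoxyphenyl ring (ring A).
Enabling feature: C1 is a methylene that is benzylic to ring B and bonded to carbinol C2. Raised to the ketone level, C1–C2 plus ring B is a 2-hydroxyacetophenone, whose OH/C=O pair chelates zinc as an enediolate and makes C2 a nucleophile. Because this carbonyl is benzylic and para-oxygenated, hydrogenolysis can erase it again together with the benzyl ethers.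
Key union: a direct catalytic asymmetric aldol of the free hydroxy ketone with a (5S)-β-silyloxy aldehyde forms C2–C3 and sets C2 and C3 (syn) in one operation.
The aldehyde comes from zingerone (ring A plus C4–C7) by carbomethoxylation (adds C3), Noyori hydrogenation (sets C5), silylation and partial reduction.
No ring is formed at any stage, since both benzene rings are bought intact. The endgame is ketone reduction followed by hydrogenolysis and desilylation.

Key step: step 7

Assumption: the (R,R) ligand is taken to deliver the (2R,3S)-syn adduct, as expected from its behaviour with the parent 2-hydroxyacetophenone. Both ligand enantiomers are commercial, so the sense can be matched if it proves opposite.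

Step 1
Reactants: 1 zingerone, 4-(4-hydroxy-3-methoxyphenyl)butan-2-one
Product: 2 4-[4-(benzyloxy)-3-methoxyphenyl]butan-2-one
Conditions: BnBr, K2CO3, DMF, rt
Reagents that add atoms: benzyl bromide, BrCc1ccccc1
Why: Williamson ether synthesis, in which K2CO3 ionises only the phenol, so that O-benzylation should proceed without touching the ketone.

Step 2
Reactants: 2 4-[4-(benzyloxy)-3-methoxyphenyl]butan-2-one
Product: 3 methyl 5-[4-(benzyloxy)-3-methoxyphenyl]-3-oxopentanoate
Conditions: NaH, (MeO)2CO, THF, reflux; 1 M HCl quench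
Reagents that add atoms: dimethyl carbonate, COC(=O)OC
Why: Crossed Claisen-type carbomethoxylation of a methyl ketone under equilibrating conditions, driven to the methyl terminus because only that regioisomer is drained off as the unhindered, fully conjugated β-keto ester enolate.

Step 3
Reactants: 3 methyl 5-[4-(benzyloxy)-3-methoxyphenyl]-3-oxopentanoate
Product: 4 methyl (3S)-5-[4-(benzyloxy)-3-methoxyphenyl]-3-hydroxypentanoate
Conditions: RuCl2[(S)-BINAP] (0.5 mol %), H2 (10 atm), MeOH, 50 °C
Reagents that add atoms: none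
Why: Noyori asymmetric hydrogenation of a β-keto ester, in which the keto ester chelates the ruthenium hydride and the (S)-BINAP quadrants direct hydride to the face that gives the (S)-carbinol (C5 of the target), while aryl benzyl ethers are inert to this homogeneous catalyst.

Step 4
Reactants: 4 methyl (3S)-5-[4-(benzyloxy)-3-methoxyphenyl]-3-hydroxypentanoate
Product: 5 methyl (3S)-5-[4-(benzyloxy)-3-methoxyphenyl]-3-[(tert-butyldimethylsilyl)oxy]pentanoate
Conditions: TBSCl, imidazole, DMF, rt
Reagents that add atoms: tert-butyldimethylsilyl chloride, CC(C)(C)[Si](C)(C)Cl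
Why: Imidazole-promoted silylation of a secondary alcohol, which is nearly neutral and should therefore avoid retro-aldol or elimination of the β-hydroxy ester and leave the stereocentre untouched.

Step 5
Reactants: 5 methyl (3S)-5-[4-(benzyloxy)-3-methoxyphenyl]-3-[(tert-butyldimethylsilyl)oxy]pentanoate
Product: 6 (3S)-5-[4-(benzyloxy)-3-methoxyphenyl]-3-[(tert-butyldimethylsilyl)oxy]pentanal
Conditions: i-Bu2AlH (1.1 equiv), CH2Cl2, −78 °C; MeOH, then aq. potassium sodium tartrate
Reagents that add atoms: none
Why: Partial reduction of an ester with i-Bu2AlH, which should stop at the aldehyde level because the tetrahedral adduct does not collapse at −78 °C before the quench.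

Step 6
Reactants: 7 2-bromo-1-[4-(benzyloxy)phenyl]ethan-1-one
Product: 9 2-hydroxy-1-[4-(benzyloxy)phenyl]ethan-1-one, via formate ester 8 (not isolated)
Conditions: HCO2Na, EtOH–H2O, reflux
Reagents that add atoms: sodium formate, [Na+].[O-]C=O
Why: SN2 displacement of the activated phenacyl bromide by formate followed by hydrolysis of the labile formate ester in the same pot, a standard entry to 2-hydroxyacetophenones that avoids strong base.

Step 7
Reactants: 6 (3S)-5-[4-(benzyloxy)-3-methoxyphenyl]-3-[(tert-butyldimethylsilyl)oxy]pentanal; 9 2-hydroxy-1-[4-(benzyloxy)phenyl]ethan-1-one (1.5 equiv)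
Product: 10 (2R,3S,5S)-1-[4-(benzyloxy)phenyl]-7-[4-(benzyloxy)-3-methoxyphenyl]-5-[(tert-butyldimethylsilyl)oxy]-2,3-dihydroxyheptan-1-one
Conditions: (R,R)-ProPhenol [2,6-bis{[(R)-2-(hydroxydiphenylmethyl)pyrrolidin-1-yl]methyl}-4-methylphenol] (10 mol %), Et2Zn (20 mol %), 4 Å MS, THF, −35 °C
Reagents that add atoms: none
Why: The ligand and two equivalents of Et2Zn form a dinuclear divalent-zinc complex whose basic site deprotonates 9 to an enediolate held as a five-membered O,O-chelate across the two zinc centres; aldehyde 6 binds to the neighbouring Lewis-acidic zinc, C2 attacks the C3 carbonyl, and proton transfer from a further molecule of 9 releases 10 and reloads the catalyst. The closest known reaction type is the zinc–ProPhenol direct asymmetric aldol addition of 2-hydroxyacetophenones to branched and unbranched aliphatic aldehydes, which gives syn-1,2-diols without preformed enolates or protection of the donor hydroxyl. No ring is closed. C2 is controlled by the chelate, which fixes the Z-enediolate geometry and exposes one face under the diphenylcarbinol arm of the ligand, and C3 is controlled by the orientation of the zinc-bound aldehyde in the same pocket (attack on its Re face), the two together giving the syn (2R,3S) array. The step needs donor/acceptor chemoselectivity: only 9 can form the chelated enediolate, so the enolisable aldehyde 6 should serve only as acceptor, and the aryl ketone, deactivated by its para-benzyloxy group, should not be attacked. It also needs catalyst control over the resident C5 centre, which the bulky, non-chelating OTBS group secures by keeping the C5 oxygen off zinc, so that the 3,5-syn relationship follows from the ligand and not from the substrate.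

Step 8
Reactants: 10 (2R,3S,5S)-1-[4-(benzyloxy)phenyl]-7-[4-(benzyloxy)-3-methoxyphenyl]-5-[(tert-butyldimethylsilyl)oxy]-2,3-dihydroxyheptan-1-one
Product: 11 (2R,3S,5S)-1-[4-(benzyloxy)phenyl]-7-[4-(benzyloxy)-3-methoxyphenyl]-5-[(tert-butyldimethylsilyl)oxy]heptane-1,2,3-triol (mixture of C1 epimers)
Conditions: NaBH4, MeOH, 0 °C
Reagents that add atoms: none
Why: Borohydride 1,2-reduction of the aryl ketone, fast enough at 0 °C to outrun epimerisation at C2, with a C1 configuration that is irrelevant because this carbinol is erased in step 9.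

Step 9
Reactants: 11 (2R,3S,5S)-1-[4-(benzyloxy)phenyl]-7-[4-(benzyloxy)-3-methoxyphenyl]-5-[(tert-butyldimethylsilyl)oxy]heptane-1,2,3-triol (mixture of C1 epimers)
Product: 13 (2S,3S,5S)-7-(4-hydroxy-3-methoxyphenyl)-1-(4-hydroxyphenyl)heptane-2,3,5-triol, via 5-O-silyl triol 12 (not isolated)
Conditions: H2 (3 atm), Pd(OH)2/C, EtOH–AcOH 9:1, rt; filter; then 1 M aq. HCl, rt
Reagents that add atoms: none
Why: Catalytic hydrogenolysis should cleave the two aryl benzyl ethers and the C1–OH bond, which is benzylic and para-oxygenated, while the aliphatic carbinols at C2, C3 and C5 are inert, and the acid that removes the silyl ether is added only after C1 has become a methylene, so that no benzylic cation can arise next to the diol and no stereocentre is touched.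

Compound list
1 | zingerone, 4-(4-hydroxy-3-methoxyphenyl)butan-2-one | COc1cc(CCC(C)=O)ccc1O | starting material
2 | 4-[4-(benzyloxy)-3-methoxyphenyl]butan-2-one | COc1cc(CCC(C)=O)ccc1OCc1ccccc1 | intermediate
3 | methyl 5-[4-(benzyloxy)-3-methoxyphenyl]-3-oxopentanoate | COc1cc(CCC(=O)CC(=O)OC)ccc1OCc1ccccc1 | intermediate
4 | methyl (3S)-5-[4-(benzyloxy)-3-methoxyphenyl]-3-hydroxypentanoate | COc1cc(CC[C@H](O)CC(=O)OC)ccc1OCc1ccccc1 | intermediate
5 | methyl (3S)-5-[4-(benzyloxy)-3-methoxyphenyl]-3-[(tert-butyldimethylsilyl)oxy]pentanoate | COc1cc(CC[C@H](O[Si](C)(C)C(C)(C)C)CC(=O)OC)ccc1OCc1ccccc1 | intermediate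
6 | (3S)-5-[4-(benzyloxy)-3-methoxyphenyl]-3-[(tert-butyldimethylsilyl)oxy]pentanal | COc1cc(CC[C@H](O[Si](C)(C)C(C)(C)C)CC=O)ccc1OCc1ccccc1 | intermediate
7 | 2-bromo-1-[4-(benzyloxy)phenyl]ethan-1-one | O=C(CBr)c1ccc(OCc2ccccc2)cc1 | starting material
8 | 2-[4-(benzyloxy)phenyl]-2-oxoethyl formate | O=COCC(=O)c1ccc(OCc2ccccc2)cc1 | intermediate
9 | 2-hydroxy-1-[4-(benzyloxy)phenyl]ethan-1-one | O=C(CO)c1ccc(OCc2ccccc2)cc1 | intermediate
10 | (2R,3S,5S)-1-[4-(benzyloxy)phenyl]-7-[4-(benzyloxy)-3-methoxyphenyl]-5-[(tert-butyldimethylsilyl)oxy]-2,3-dihydroxyheptan-1-one | COc1cc(CC[C@H](O[Si](C)(C)C(C)(C)C)C[C@H](O)[C@@H](O)C(=O)c2ccc(OCc3ccccc3)cc2)ccc1OCc1ccccc1 | intermediate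
11 | (2R,3S,5S)-1-[4-(benzyloxy)phenyl]-7-[4-(benzyloxy)-3-methoxyphenyl]-5-[(tert-butyldimethylsilyl)oxy]heptane-1,2,3-triol, C1 epimers | COc1cc(CC[C@H](O[Si](C)(C)C(C)(C)C)C[C@H](O)[C@@H](O)C(O)c2ccc(OCc3ccccc3)cc2)ccc1OCc1ccccc1 | intermediate
12 | (2S,3S,5S)-5-[(tert-butyldimethylsilyl)oxy]-7-(4-hydroxy-3-methoxyphenyl)-1-(4-hydroxyphenyl)heptane-2,3-diol | COc1cc(CC[C@H](O[Si](C)(C)C(C)(C)C)C[C@H](O)[C@@H](O)Cc2ccc(O)cc2)ccc1O | intermediate
13 | (2S,3S,5S)-7-(4-hydroxy-3-methoxyphenyl)-1-(4-hydroxyphenyl)heptane-2,3,5-triol | COc1cc(CC[C@H](O)C[C@H](O)[C@@H](O)Cc2ccc(O)cc2)ccc1O | target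

Total step count: 9. Longest linear sequence: 8 (steps 1 to 5, then 7, 8 and 9).

Steps most likely to fail

Step 7. Facial selectivity may erode, because the intrinsic 1,3-anti preference of a β-silyloxy aldehyde opposes the catalyst. The aldehyde may also be lost through self-aldolisation or β-elimination of silanol. The fallback replaces catalyst control by auxiliary control; it sets out from 6 and comes back at 12. Aldehyde 6 would be added to the dibutylboron Z-enolate of commercial (R)-4-benzyl-3-[(benzyloxy)acetyl]oxazolidin-2-one (Bu2BOTf, Et3N, CH2Cl2, −78 to 0 °C). This Evans syn glycolate aldol gives the imide aldol adduct F1. Transamidation with MeNHOMe·HCl and AlMe3 would give the Weinreb amide F2. Excess 4-(benzyloxy)phenylmagnesium bromide (Weinreb ketone synthesis) would give the 2-O-benzyl ketone F3, and NaBH4 would give the 2-O-benzyl benzylic alcohol F4. Hydrogenolysis under the first half of the step 9 conditions should then remove three benzyl groups and the C1 oxygen to give 12.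

Step 9. The benzylic C–O cleavage may stall once the benzyl ethers are gone. If more acid is used to force it, a 1,2-hydride shift from C2 to a C1 cation may follow. The fallback activates the C1 oxygen as an ester so that it leaves under neutral conditions; it sets out from 11 and comes back at 13. Peracetylation (Ac2O, pyridine, DMAP) would give the triacetate F5. Neutral hydrogenolysis (H2, Pd/C, EtOAc) should cleave the benzylic acetate and both benzyl ethers to give the diacetate bisphenol F6. Methanolic HCl would then remove the two acetates and the silyl group to give 13.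

Step 5. The ester may be over-reduced to the primary alcohol, and silanol may be lost by β-elimination from the aldehyde during a slow work-up. The fallback trades the partial reduction for a full reduction and reoxidation; it sets out from 5 and comes back at 6. LiBH4 in THF would give the primary alcohol F7, and buffered Dess–Martin periodinane in CH2Cl2 would oxidise it to 6.

Further compounds
F1 | step 7 | (R)-4-benzyl-3-{(2R,3S,5S)-2-(benzyloxy)-7-[4-(benzyloxy)-3-methoxyphenyl]-5-[(tert-butyldimethylsilyl)oxy]-3-hydroxyheptanoyl}oxazolidin-2-one | COc1cc(CC[C@H](O[Si](C)(C)C(C)(C)C)C[C@H](O)[C@@H](OCc2ccccc2)C(=O)N2[C@H](Cc3ccccc3)COC2=O)ccc1OCc1ccccc1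
F2 | step 7 | (2R,3S,5S)-2-(benzyloxy)-7-[4-(benzyloxy)-3-methoxyphenyl]-5-[(tert-butyldimethylsilyl)oxy]-3-hydroxy-N-methoxy-N-methylheptanamide | COc1cc(CC[C@H](O[Si](C)(C)C(C)(C)C)C[C@H](O)[C@@H](OCc2ccccc2)C(=O)N(C)OC)ccc1OCc1ccccc1
F3 | step 7 | (2R,3S,5S)-2-(benzyloxy)-1-[4-(benzyloxy)phenyl]-7-[4-(benzyloxy)-3-methoxyphenyl]-5-[(tert-butyldimethylsilyl)oxy]-3-hydroxyheptan-1-one | COc1cc(CC[C@H](O[Si](C)(C)C(C)(C)C)C[C@H](O)[C@@H](OCc2ccccc2)C(=O)c2ccc(OCc3ccccc3)cc2)ccc1OCc1ccccc1
F4 | step 7 | (2R,3S,5S)-2-(benzyloxy)-1-[4-(benzyloxy)phenyl]-7-[4-(benzyloxy)-3-methoxyphenyl]-5-[(tert-butyldimethylsilyl)oxy]heptane-1,3-diol, C1 epimers | COc1cc(CC[C@H](O[Si](C)(C)C(C)(C)C)C[C@H](O)[C@@H](OCc2ccccc2)C(O)c2ccc(OCc3ccccc3)cc2)ccc1OCc1ccccc1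
F5 | step 9 | (2R,3S,5S)-1-[4-(benzyloxy)phenyl]-7-[4-(benzyloxy)-3-methoxyphenyl]-5-[(tert-butyldimethylsilyl)oxy]heptane-1,2,3-triyl triacetate, C1 epimers | COc1cc(CC[C@H](O[Si](C)(C)C(C)(C)C)C[C@H](OC(C)=O)[C@@H](OC(C)=O)C(OC(C)=O)c2ccc(OCc3ccccc3)cc2)ccc1OCc1ccccc1
F6 | step 9 | (2S,3S,5S)-5-[(tert-butyldimethylsilyl)oxy]-7-(4-hydroxy-3-methoxyphenyl)-1-(4-hydroxyphenyl)heptane-2,3-diyl diacetate | COc1cc(CC[C@H](O[Si](C)(C)C(C)(C)C)C[C@H](OC(C)=O)[C@@H](OC(C)=O)Cc2ccc(O)cc2)ccc1O
F7 | step 5 | (3S)-5-[4-(benzyloxy)-3-methoxyphenyl]-3-[(tert-butyldimethylsilyl)oxy]pentan-1-ol | COc1cc(CC[C@H](O[Si](C)(C)C(C)(C)C)CCO)ccc1OCc1ccccc1
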